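A flat stretch of Pdt invites the reading that something has been used up, but the violet run still holds 82.6 % of its Sbt and 88.4 % of its Ptn at 11 min.

all flasks: Ctl 0.00750 M
- grey: Sbt 0.250 M; Ptn 0.750 M
- green: Sbt 0.130 M; Ptn 0.630 M
- violet: Sbt 0.500 M; Ptn 0.750 M
- red: Sbt 0.250 M; Ptn 1.10 M
- blue: Sbt 0.100 M; Ptn 0.300 M; time 11 min

| run | time / min | [Pdt] / M |
|---|---|---|
| grey run | 1.4 | 0.038 |
| grey run | 2.8 | 0.056 |
| grey run | 4.1 | 0.068 |
| grey run | 5.5 | 0.072 |
| grey run | 6.9 | 0.078 |
| grey run | 8.2 | 0.086 |
| grey run | 9.6 | 0.081 |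
| grey run | 11 | 0.084 |
| green run | 1.4 | 0.019 |
| green run | 2.8 | 0.037 |
| green run | 4.1 | 0.042 |
| green run | 5.5 | 0.044 |
| green run | 6.9 | 0.056 |
| green run | 8.2 | 0.057 |
| green run | 9.6 | 0.060 |
| green run | 11 | 0.066 |
| violet run | 1.4 | 0.050 |
| violet run | 2.8 | 0.074 |
| violet run | 4.1 | 0.081 |
| violet run | 5.5 | 0.083 |
| violet run | 6.9 | 0.082 |
| violet run | 8.2 | 0.091 |
| violet run | 9.6 | 0.083 |
| violet run | 11 | 0.087 |
| red run | 1.4 | 0.053 |
| red run | 2.8 | 0.081 |
| red run | 4.1 | 0.100 |
| red run | 5.5 | 0.106 |
| red run | 6.9 | 0.114 |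
| red run | 8.2 | 0.119 |
| red run | 9.6 | 0.117 |
| red run | 11 | 0.125 |

(readings scatter by 0.003 M)

- Overall: Sbt + Ptn -> Pdt, with Ctl as catalyst.
- Constant volume, constant temperature.
- Bound and free are read together.
- "The second partner" is Ptn.
- An order is taken over about fifteen percent of the charge, up and down.

1. the exponent of [Sbt] in the starting rate at the charge of the grey run (at the point where two percent of the Sbt have become Pdt) (one fixed amount of Pdt, the same in the runs compared)
2. the exponent of [Ptn] in the starting rate at the charge of the grey run (at the point where two percent of the Sbt have become Pdt)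
3. Pdt in the blue run at 11 min, as a share of the Sbt charged

What stays nearly constant is the reading at 11 min as a fraction of the Ptn charged: 11.2 % in grey, 11.6 % in violet and 11.4 % in red, although violet has twice the Sbt of grey. The violet value is carried as the ceiling per Ptn: the Pdt a flask reaches when its curve has gone flat, as a fraction of the Ptn charged.

On the blue charge, this ceiling comes to 34.8 % of the Sbt charged. The approach to it needs a clock, and the green run, still rising at 11 min, supplies one: at 2.8 min its reading is 5.87 % of its Ptn, half its ceiling. With Sbt frozen at its charge, the approach is pseudo-first-order, with constant 0.248 min⁻¹ in green. Scaled in proportion to Sbt, that is 0.190 min⁻¹ in blue, and this estimate puts blue at 30.5 % of its Sbt by 11 min.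

The weak link is the frozen Sbt, since the green reading at 2.8 min is already 28.5 % of its Sbt charge. Taken midway, green's clock ran on 85.8 % of its Sbt charge, and blue's runs on about 82.6 % of its own. The reforged blue constant is 0.183 min⁻¹, slightly slower, and this reckoning commits to 30.2 %.

The forecast gives 30 % (25 % to 35 %), with orders of 0.6 in Sbt and 1.05 in Ptn, on the ground that “total turnovers are proportional to Ptn”.

The flask gives 28.5 %, with orders of 0.83 in Sbt and 1.1 in Ptn. The Sbt order lies above the forecast's range, while the other two values lie within theirs.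

    Ctl + Sbt ⇌ Ctl.Sbt, settled at all times (0.9340 M⁻¹)
    Ctl.Sbt + Ptn → Pdt + Ctl + Lvg (35.22 M⁻¹ min⁻¹)
    Ctl + Sbt → Z + Sbt (1.992 M⁻¹ min⁻¹)

The blue run at 11 min holds 9.51 % of its Ptn charge as Pdt, which is below the ceiling of 11.6 %. The passing of Ctl into Z lowers the Pdt of the blue run: with that step removed from the blue run, Pdt at 11 min rises from 28.5 % to 49.7 % of the Sbt charged, which passes the blue ceiling of 34.8 %.

(The data are calculated from invented constants.)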